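The route rests on disconnecting the C1'–C6' bond of the 2,4-dihydroxy-6-methylbenzoyl (orsellinoyl) ring on C6 of the naphthoquinone. That ring (C1'–C6', methyl on C6') is read as the folded form of a linear octane-1,3,5,7-tetraone. One base-mediated aldol condensation of the chain C2 methylene onto the C7 acetyl group closes the ring and delivers the tetra-ortho-substituted diaryl ketone without any attack on a shielded carbonyl. The precursor is a 1,2,4,5-tetramethoxynaphthalene carrying the tetraketone chain at C6 and a silyl-protected 2-hydroxyethyl group at C7, the seed of the hydroxypyranone. The methyl ethers hold the hydroxyquinone latent until a final demethylation–autoxidation.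

Key step: step 7

Remarks on the chemistry:
- Naphthalene locants are those of the target quinone (C1 and C4 carbonyl carbons, C2–OH, C5–OH, aroyl on C6, side chain on C7); primed locants belong to the orsellinoyl ring; TBS = tert-butyldimethylsilyl; LDA is used as a purchased solution.
- The target has no stereocentre. Compounds 6, 11 and 17 are formed as racemates or stereoisomer mixtures, and their stereo elements disappear in the same or the next step. Lithiated forms of 1, 3, 4, 9 and 16 are treated as reagent states and carry no number.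
- The structures of the key-step precursor (10) and product (12) needed no correction. The changes made are around them: the phenols are masked as methyl ethers, and a single final ether cleavage with autoxidation replaces separate oxidation, hydrolysis and deprotection steps.

Step 1
Reactants: 1 2,4,5-trimethoxybenzoic acid
Product: 2 2,4,5-trimethoxy-6-methylbenzoic acid
Conditions: s-BuLi (2.2 equiv), TMEDA, THF, −78 °C; MeI (excess), −78 °C → rt; 1 M HCl
Reagents that add atoms: iodomethane, CI
Why: Directed ortho-metalation of the unprotected benzoic acid: the lithium carboxylate binds s-BuLi/TMEDA and, reinforced by the neighbouring 5-OMe, should direct deprotonation to C6 in preference to C3 between two methoxy groups, and the aryllithium is then methylated by MeI (SN2).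

Step 2
Reactants: 2 2,4,5-trimethoxy-6-methylbenzoic acid
Product: 3 methyl 2,4,5-trimethoxy-6-methylbenzoate
Conditions: MeI, K2CO3, DMF, rt
Reagents that add atoms: iodomethane, CI
Why: O-alkylation of the carboxylate with MeI (SN2 at methyl) forms the ester without addition to the di-ortho-substituted carbonyl, which would make an acid-catalysed esterification slow.

Step 3
Reactants: 4 tert-butyl(but-3-yn-1-yloxy)dimethylsilane
Product: 5 methyl 5-(tert-butyldimethylsilyloxy)pent-2-ynoate
Conditions: n-BuLi, THF, −78 °C; ClCO2Me, −78 → 0 °C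
Reagents that add atoms: methyl chloroformate, COC(=O)Cl
Why: Deprotonation of the terminal alkyne and C-acylation of the lithium acetylide with a chloroformate is the standard route to alk-2-ynoates, and the silyl ether is inert to it.

Step 4
Reactants: 3 methyl 2,4,5-trimethoxy-6-methylbenzoate; 5 methyl 5-(tert-butyldimethylsilyloxy)pent-2-ynoate
Product: 7 methyl 7-[2-(tert-butyldimethylsilyloxy)ethyl]-5-hydroxy-1,2,4-trimethoxynaphthalene-6-carboxylate, via lithium allenolate 6 (not isolated)
Conditions: LDA (1.05 equiv), THF, −78 °C; then 5, −78 °C → rt; 1 M HCl (work-up)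
Reagents that add atoms: none
Why: Staunton–Weinreb-type Michael–Dieckmann annulation: LDA lithiates the methyl group of 3 (lateral lithiation), the benzylic anion adds to C3 of the ynoate, allenolate 6 closes onto the aryl ester (6-exo-trig) with loss of methoxide, and the ring tautomerises to the naphthol because the acceptor is already at the alkyne oxidation level.

Step 5
Reactants: 7 methyl 7-[2-(tert-butyldimethylsilyloxy)ethyl]-5-hydroxy-1,2,4-trimethoxynaphthalene-6-carboxylate
Product: 8 methyl 7-[2-(tert-butyldimethylsilyloxy)ethyl]-1,2,4,5-tetramethoxynaphthalene-6-carboxylate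
Conditions: MeI, Cs2CO3, DMF, 40 °C
Reagents that add atoms: iodomethane, CI
Why: Williamson O-methylation, in which the caesium naphtholate in DMF overcomes the hydrogen bond to the ester and the crowding by the peri 4-OMe.

Step 6
Reactants: 8 methyl 7-[2-(tert-butyldimethylsilyloxy)ethyl]-1,2,4,5-tetramethoxynaphthalene-6-carboxylate; 9 heptane-2,4,6-trione
Product: 10 1-{7-[2-(tert-butyldimethylsilyloxy)ethyl]-1,2,4,5-tetramethoxynaphthalen-6-yl}octane-1,3,5,7-tetraone
Conditions: 9 (2.5 equiv), LDA (exactly 3 equiv per 9), THF, 0 °C; then 8, 0 °C → rt; cold 1 M HCl to pH 4–5; crude 10 used the same day without chromatography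
Reagents that add atoms: none
Why: Claisen-type acylation of a polyanion: the trianion of 9 reacts only through its terminal, last-formed and most basic carbanion, 8 has no α-hydrogen and can act only as acyl donor, and the absence of free LDA limits deprotonation of the benzylic methylene of 8.

Step 7
Reactants: 10 1-{7-[2-(tert-butyldimethylsilyloxy)ethyl]-1,2,4,5-tetramethoxynaphthalen-6-yl}octane-1,3,5,7-tetraone
Product: 12 (2,4-dihydroxy-6-methylphenyl){7-[2-(tert-butyldimethylsilyloxy)ethyl]-1,2,4,5-tetramethoxynaphthalen-6-yl}methanone, via cyclic aldol 11 (not isolated)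
Conditions: 1 M aq. KOH, MeOH (cosolvent), N2, rt; then 1 M HCl to pH 5, 0 °C
Reagents that add atoms: none
Why: Hydroxide enolises the chain reversibly, and in the reactive form C2, the central carbon of the C1–C3 diketonate, adds to the terminal C7 acetyl carbonyl to give cyclic aldol 11, which loses water and enolises to the aromatic ring. The closest known reaction type is the base-mediated aldol cyclisation of 1-aryloctane-1,3,5,7-tetraones to 2,4-dihydroxy-6-methylbenzophenones. The ring closes in the 6-(enolexo)-exo-trig mode and the new bond is C1'–C6'. No stereocentre remains, since both centres of 11 are lost on dehydration and aromatisation. The selectivity needed is C2→C7 over the only other six-membered aldol, C6→C1; it is secured by the C1 carbonyl being flanked by 5-OMe and the C7 side chain, while the C8 methyl is not deprotonated in water, so the C8→C3 mode is closed. Room temperature in degassed aqueous methanol should keep the silyl ether and prevent displacement of 5-OMe by the new 2'-phenoxide (xanthone closure), and the crowded ketone is formed without any nucleophile attacking a shielded carbonyl.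

Step 8
Reactants: 12 (2,4-dihydroxy-6-methylphenyl){7-[2-(tert-butyldimethylsilyloxy)ethyl]-1,2,4,5-tetramethoxynaphthalen-6-yl}methanone
Product: 13 (2,4-dimethoxy-6-methylphenyl){7-[2-(tert-butyldimethylsilyloxy)ethyl]-1,2,4,5-tetramethoxynaphthalen-6-yl}methanone
Conditions: MeI (excess), K2CO3, DMF, 40 °C
Reagents that add atoms: iodomethane, CI
Why: Williamson methylation of both phenols (the chelated 2'-OH needs the excess and gentle warming) masks them against the hypervalent iodine oxidant and the amide base of steps 10–12, and the ethers leave together with the naphthalene methyl ethers in step 14.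

Step 9
Reactants: 13 (2,4-dimethoxy-6-methylphenyl){7-[2-(tert-butyldimethylsilyloxy)ethyl]-1,2,4,5-tetramethoxynaphthalen-6-yl}methanone
Product: 14 (2,4-dimethoxy-6-methylphenyl)[7-(2-hydroxyethyl)-1,2,4,5-tetramethoxynaphthalen-6-yl]methanone
Conditions: TBAF, THF, 0 °C → rt; H2O (work-up)
Reagents that add atoms: none
Why: Fluoride-induced cleavage of the Si–O bond (desilylation) frees the primary alcohol, and nothing else in 13 reacts with TBAF.

Step 10
Reactants: 14 (2,4-dimethoxy-6-methylphenyl)[7-(2-hydroxyethyl)-1,2,4,5-tetramethoxynaphthalen-6-yl]methanone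
Product: 15 2-[6-(2,4-dimethoxy-6-methylbenzoyl)-1,2,4,5-tetramethoxynaphthalen-7-yl]acetaldehyde
Conditions: Dess–Martin periodinane, CH2Cl2, 0 °C → rt
Reagents that add atoms: none
Why: Dess–Martin oxidation stops at the aldehyde under neutral conditions and should spare the electron-rich tetramethoxynaphthalene; 15 is used at once because arylacetaldehydes enolise readily.

Step 11
Reactants: 15 2-[6-(2,4-dimethoxy-6-methylbenzoyl)-1,2,4,5-tetramethoxynaphthalen-7-yl]acetaldehyde; 16 2,2,6-trimethyl-4H-1,3-dioxin-4-one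
Product: 17 6-{3-[6-(2,4-dimethoxy-6-methylbenzoyl)-1,2,4,5-tetramethoxynaphthalen-7-yl]-2-hydroxypropyl}-2,2-dimethyl-4H-1,3-dioxin-4-one (racemic)
Conditions: 16 (2.5 equiv), LDA, THF, −78 °C; then 15, −78 °C; AcOH quench
Reagents that add atoms: none
Why: Vinylogous aldol addition: the lithium dienolate of 16 attacks the aldehyde through its exocyclic γ-carbon at −78 °C, where addition should outrun enolisation of the arylacetaldehyde and the shielded diaryl ketone is inert; the new carbinol centre is formed without control (racemate) and is removed in step 12.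

Step 12
Reactants: 17 6-{3-[6-(2,4-dimethoxy-6-methylbenzoyl)-1,2,4,5-tetramethoxynaphthalen-7-yl]-2-hydroxypropyl}-2,2-dimethyl-4H-1,3-dioxin-4-one
Product: 18 6-{3-[6-(2,4-dimethoxy-6-methylbenzoyl)-1,2,4,5-tetramethoxynaphthalen-7-yl]-2-oxopropyl}-2,2-dimethyl-4H-1,3-dioxin-4-one
Conditions: Dess–Martin periodinane, CH2Cl2, rt
Reagents that add atoms: none
Why: Dess–Martin oxidation of the secondary alcohol to the β-keto dioxinone is a standard operation on dioxinone aldol adducts and erases the stereocentre.

Step 13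
Reactants: 18 6-{3-[6-(2,4-dimethoxy-6-methylbenzoyl)-1,2,4,5-tetramethoxynaphthalen-7-yl]-2-oxopropyl}-2,2-dimethyl-4H-1,3-dioxin-4-one
Product: 20 6-{[6-(2,4-dimethoxy-6-methylbenzoyl)-1,2,4,5-tetramethoxynaphthalen-7-yl]methyl}-4-hydroxy-2H-pyran-2-one, via acylketene 19 (not isolated)
Conditions: PhMe, 110 °C
Reagents that add atoms: none
Why: Thermal retro-hetero-Diels–Alder reaction of the dioxinone expels acetone, and acylketene 19 is trapped by the enol oxygen of its own δ-ketone (six-membered lactonisation), the standard dioxinone route to 6-substituted 4-hydroxy-2-pyranones.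

Step 14
Reactants: 20 6-{[6-(2,4-dimethoxy-6-methylbenzoyl)-1,2,4,5-tetramethoxynaphthalen-7-yl]methyl}-4-hydroxy-2H-pyran-2-one
Product: 22 6-{[6-(2,4-dihydroxy-6-methylbenzoyl)-2,5-dihydroxy-1,4-dioxo-1,4-dihydronaphthalen-7-yl]methyl}-4-hydroxy-2H-pyran-2-one (target), via naphthalenetetrol 21 (not isolated)
Conditions: BBr3 (excess), CH2Cl2, −78 °C → rt; then H2O–THF, air, rt
Reagents that add atoms: none
Why: Exhaustive Lewis-acid ether cleavage with BBr3 removes all six aryl methyl groups, and the 1,2,4-trihydroxylated ring of 21 autoxidises on aerobic work-up to the 2-hydroxy-1,4-quinone (as 1,2,4-trihydroxynaphthalene gives lawsone); its two quinone tautomers are one compound, so no regiochemical question arises, and ring B with its single hydroxyl cannot form a quinone.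

Compound list
1 | 2,4,5-trimethoxybenzoic acid | COc1cc(OC)c(C(=O)O)cc1OC | starting material
2 | 2,4,5-trimethoxy-6-methylbenzoic acid | Cc1c(C(=O)O)c(OC)cc(OC)c1OC | intermediate
3 | methyl 2,4,5-trimethoxy-6-methylbenzoate | COC(=O)c1c(C)c(OC)c(OC)cc1OC | intermediate
4 | tert-butyl(but-3-yn-1-yloxy)dimethylsilane | C#CCCO[Si](C)(C)C(C)(C)C | starting material
5 | methyl 5-(tert-butyldimethylsilyloxy)pent-2-ynoate | COC(=O)C#CCCO[Si](C)(C)C(C)(C)C | intermediate
6 | lithium allenolate from addition of lithiated 3 to C3 of 5 (racemic allene axis) | COC([O-])=C=C(CCO[Si](C)(C)C(C)(C)C)Cc1c(OC)c(OC)cc(OC)c1C(=O)OC.[Li+] | intermediate (not isolated)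
7 | methyl 7-[2-(tert-butyldimethylsilyloxy)ethyl]-5-hydroxy-1,2,4-trimethoxynaphthalene-6-carboxylate | COC(=O)c1c(CCO[Si](C)(C)C(C)(C)C)cc2c(OC)c(OC)cc(OC)c2c1O | intermediate
8 | methyl 7-[2-(tert-butyldimethylsilyloxy)ethyl]-1,2,4,5-tetramethoxynaphthalene-6-carboxylate | COC(=O)c1c(CCO[Si](C)(C)C(C)(C)C)cc2c(OC)c(OC)cc(OC)c2c1OC | intermediate
9 | heptane-2,4,6-trione | CC(=O)CC(=O)CC(C)=O | starting material
10 | 1-{7-[2-(tert-butyldimethylsilyloxy)ethyl]-1,2,4,5-tetramethoxynaphthalen-6-yl}octane-1,3,5,7-tetraone | CC(=O)CC(=O)CC(=O)CC(=O)c1c(CCO[Si](C)(C)C(C)(C)C)cc2c(OC)c(OC)cc(OC)c2c1OC | intermediate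
11 | 4-aroyl-5-hydroxy-5-methylcyclohexane-1,3-dione, aroyl = the naphthalene-6-carbonyl group of 10 (mixture of stereoisomers) | CC1(O)CC(=O)CC(=O)C1C(=O)c1c(CCO[Si](C)(C)C(C)(C)C)cc2c(OC)c(OC)cc(OC)c2c1OC | intermediate (not isolated)
12 | (2,4-dihydroxy-6-methylphenyl){7-[2-(tert-butyldimethylsilyloxy)ethyl]-1,2,4,5-tetramethoxynaphthalen-6-yl}methanone | Cc1cc(O)cc(O)c1C(=O)c1c(CCO[Si](C)(C)C(C)(C)C)cc2c(OC)c(OC)cc(OC)c2c1OC | intermediate
13 | (2,4-dimethoxy-6-methylphenyl){7-[2-(tert-butyldimethylsilyloxy)ethyl]-1,2,4,5-tetramethoxynaphthalen-6-yl}methanone | Cc1cc(OC)cc(OC)c1C(=O)c1c(CCO[Si](C)(C)C(C)(C)C)cc2c(OC)c(OC)cc(OC)c2c1OC | intermediate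
14 | (2,4-dimethoxy-6-methylphenyl)[7-(2-hydroxyethyl)-1,2,4,5-tetramethoxynaphthalen-6-yl]methanone | Cc1cc(OC)cc(OC)c1C(=O)c1c(CCO)cc2c(OC)c(OC)cc(OC)c2c1OC | intermediate
15 | 2-[6-(2,4-dimethoxy-6-methylbenzoyl)-1,2,4,5-tetramethoxynaphthalen-7-yl]acetaldehyde | Cc1cc(OC)cc(OC)c1C(=O)c1c(CC=O)cc2c(OC)c(OC)cc(OC)c2c1OC | intermediate
16 | 2,2,6-trimethyl-4H-1,3-dioxin-4-one | CC1=CC(=O)OC(C)(C)O1 | starting material
17 | 6-{3-[6-(2,4-dimethoxy-6-methylbenzoyl)-1,2,4,5-tetramethoxynaphthalen-7-yl]-2-hydroxypropyl}-2,2-dimethyl-4H-1,3-dioxin-4-one (racemic) | Cc1cc(OC)cc(OC)c1C(=O)c1c(CC(O)CC3=CC(=O)OC(C)(C)O3)cc2c(OC)c(OC)cc(OC)c2c1OC | intermediate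
18 | 6-{3-[6-(2,4-dimethoxy-6-methylbenzoyl)-1,2,4,5-tetramethoxynaphthalen-7-yl]-2-oxopropyl}-2,2-dimethyl-4H-1,3-dioxin-4-one | Cc1cc(OC)cc(OC)c1C(=O)c1c(CC(=O)CC3=CC(=O)OC(C)(C)O3)cc2c(OC)c(OC)cc(OC)c2c1OC | intermediate
19 | 6-[6-(2,4-dimethoxy-6-methylbenzoyl)-1,2,4,5-tetramethoxynaphthalen-7-yl]-3,5-dioxohex-1-en-1-one (acylketene) | Cc1cc(OC)cc(OC)c1C(=O)c1c(CC(=O)CC(=O)C=C=O)cc2c(OC)c(OC)cc(OC)c2c1OC | intermediate (not isolated)
20 | 6-{[6-(2,4-dimethoxy-6-methylbenzoyl)-1,2,4,5-tetramethoxynaphthalen-7-yl]methyl}-4-hydroxy-2H-pyran-2-one | Cc1cc(OC)cc(OC)c1C(=O)c1c(Cc3cc(O)cc(=O)o3)cc2c(OC)c(OC)cc(OC)c2c1OC | intermediate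
21 | 6-{[6-(2,4-dihydroxy-6-methylbenzoyl)-1,2,4,5-tetrahydroxynaphthalen-7-yl]methyl}-4-hydroxy-2H-pyran-2-one | Cc1cc(O)cc(O)c1C(=O)c1c(Cc3cc(O)cc(=O)o3)cc2c(O)c(O)cc(O)c2c1O | intermediate (not isolated)
22 | 6-{[6-(2,4-dihydroxy-6-methylbenzoyl)-2,5-dihydroxy-1,4-dioxo-1,4-dihydronaphthalen-7-yl]methyl}-4-hydroxy-2H-pyran-2-one (CNP0158797.0) | Cc1cc(O)cc(O)c1C(=O)c1c(Cc2cc(O)cc(=O)o2)cc2c(c1O)C(=O)C=C(O)C2=O | target

Total step count: 14. Longest linear sequence: 13 steps (1 → 22 through steps 1, 2 and 4–14; step 3 is the side branch).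

Steps most likely to fail

Step 6. The trianion meets an ester carbonyl that is twisted out of the ring plane and flanked on both sides, so addition may be slower than proton transfer from the C7 benzylic methylene (followed by loss of silanolate) or than decay of the polyanion on warming. The fallback sets out from 8 and returns at 10. The small hydride of DIBAL-H (CH2Cl2, −78 °C) reduces the shielded ester to {7-[2-(tert-butyldimethylsilyloxy)ethyl]-1,2,4,5-tetramethoxynaphthalen-6-yl}methanol F1. Dess–Martin oxidation gives 7-[2-(tert-butyldimethylsilyloxy)ethyl]-1,2,4,5-tetramethoxynaphthalene-6-carbaldehyde F2. The trianion of 9 adds through its terminal carbon to this much more accessible carbonyl at −78 °C to give racemic 1-hydroxy-1-{7-[2-(tert-butyldimethylsilyloxy)ethyl]-1,2,4,5-tetramethoxynaphthalen-6-yl}octane-3,5,7-trione F3. IBX (DMSO, rt) then oxidises the benzylic β-hydroxy ketone to 10.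

Step 7. The chain may fold through another enolate (closure of C6 onto the naphthyl ketone), be cut by hydroxide in a retro-Claisen cleavage, or close through oxygen to a pyranone when the mixture is acidified. The fallback sets out from 8, returns at 14 and builds the diaryl ketone by aryl-metal addition instead of ring folding. TBAF (THF) frees the alkoxide of 8, which closes onto the neighbouring ester to give the δ-lactone 6,7,9,10-tetramethoxy-3,4-dihydro-1H-naphtho[2,3-c]pyran-1-one F4, whose carbonyl lies in the ring plane and is open to attack. 2-Bromo-1,5-dimethoxy-3-methylbenzene F5, from NBS bromination of 3,5-dimethoxytoluene, is converted to the aryllithium (n-BuLi, THF, −78 °C) and added once to F4. The lithium hemiketal opens on work-up to the hydroxyethyl diaryl ketone 14.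

Step 4. The benzylic anion may act as a base toward the propargylic methylene of 5 (isomerisation to the allenoate and oligomerisation) instead of adding to C3. The fallback sets out from 5 and returns at 7. Catalytic NaOMe in MeOH adds methanol across the triple bond to give methyl (E)-3-methoxy-5-(tert-butyldimethylsilyloxy)pent-2-enoate F6, an acyclic counterpart of the 4-methoxypyranone acceptors. Lithiated 3 adds to F6 in the conjugate sense, and Dieckmann closure followed by loss of methoxide should give naphthol 7 by an addition–elimination annulation.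

Further compounds
F1 | step 6 | {7-[2-(tert-butyldimethylsilyloxy)ethyl]-1,2,4,5-tetramethoxynaphthalen-6-yl}methanol | OCc1c(CCO[Si](C)(C)C(C)(C)C)cc2c(OC)c(OC)cc(OC)c2c1OC
F2 | step 6 | 7-[2-(tert-butyldimethylsilyloxy)ethyl]-1,2,4,5-tetramethoxynaphthalene-6-carbaldehyde | O=Cc1c(CCO[Si](C)(C)C(C)(C)C)cc2c(OC)c(OC)cc(OC)c2c1OC
F3 | step 6 | 1-hydroxy-1-{7-[2-(tert-butyldimethylsilyloxy)ethyl]-1,2,4,5-tetramethoxynaphthalen-6-yl}octane-3,5,7-trione (racemic) | CC(=O)CC(=O)CC(=O)CC(O)c1c(CCO[Si](C)(C)C(C)(C)C)cc2c(OC)c(OC)cc(OC)c2c1OC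
F4 | step 7 | 6,7,9,10-tetramethoxy-3,4-dihydro-1H-naphtho[2,3-c]pyran-1-one | O=C1OCCc2cc3c(OC)c(OC)cc(OC)c3c(OC)c12
F5 | step 7 | 2-bromo-1,5-dimethoxy-3-methylbenzene | Cc1cc(OC)cc(OC)c1Br
F6 | step 4 | methyl (E)-3-methoxy-5-(tert-butyldimethylsilyloxy)pent-2-enoate | CO/C(CCO[Si](C)(C)C(C)(C)C)=C/C(=O)OC
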